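At a reading after 15 min, how many chains have begun, and how long are they?

free monomer 0.020 M; pre-initiator 64 µM; impurity 85 µM; time 15 min

- average number of monomer units in a chain (chains begun, living or dead) at 15 min
- part of the free monomer that has reacted at 15 min

- the average divides the monomer in chains by the number of chains begun, living and dead together
- run time (flask): 15 min

    free monomer + initiator → living end + monomer in chains (k1 = 0.046 M⁻¹ s⁻¹)
    initiator + impurity → spent initiator (k2 = 480 M⁻¹ s⁻¹)
    monomer in chains → over-reaction product (k3 = 1.5 × 10⁻⁵ s⁻¹)
    free monomer + living end → monomer in chains + living end, rate k4*[living end]*[free monomer] (k4 = 100 M⁻¹ s⁻¹)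
    pre-initiator ⇌ initiator (K5 = 0.14, k5 = 0.031 s⁻¹)

Where does the initiator go? Apart from returning to pre-initiator, it either takes free monomer and begins a chain, or meets impurity and is spent. Both rates contain the initiator, so their ratio depends on the other partners. I name the split level: the impurity concentration at which, with free monomer as charged, both paths take initiator equally, 1.92 µM.

And at the start? Impurity stands at 85 µM, so hardly any initiator begins a chain: starts run at 2.26 % of losses.

Does that ratio hold? No, it drifts upward as impurity falls. Summed over that fall, with free monomer taken as constant, chains begun equal the split level times ln(impurity charged / impurity left).

But how much impurity is left? Initiator follows its pre-initiator, because the exchange relaxes in 2.75 s, faster than the 0.28 min loss to impurity. So 12.3 % of the pool is initiator. Pool and impurity then fall together, their difference staying near 21.0 µM. Integrating this second-order loss leaves 4.05 as the impurity-to-pool ratio, hence 27.9 µM of impurity and 2.14 µM of chains.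

And the conversion? Living ends add free monomer, and I put their average over the run at 1.42 µM, which is a guess. Free monomer then decays pseudo-first-order, giving 12.0 % reacted and a length of 1130.

The forecast gives 1100 and 10.5 %, with an initiator pool “that the impurity mostly consumes”. Both numbers are lower than my 1130 and 12.0 %.

The simulation gives 1140 and 11.2 %.

At the reading in this flask, initiator's half-life against impurity, 0.81 min, is still shorter than its 14 min against free monomer, though their ratio has narrowed from 44.3 to 17.5. A run whose answers stand away from the forecast's is the neighbour flask with 2.6 × 10⁻⁴ M of pre-initiator, where impurity is down to 0.011 % of its charge and free monomer to 49 %. The split level, scaled by the mean free monomer, gives 13.0 µM of chains there. The computed neighbour holds 1.39 × 10⁻⁵ M of living ends, with length 735 and 51.4 % reacted.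

(Its constants were drawn at random within sensible limits, and the outcome is calculated.)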